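If the wait for second substrate fills a whole turn of the catalyst, the rate follows what is left of it; if that wait takes no time, the rate ignores it. You want to know where this flask stands between those extremes.

- autumn: starting material 0.10 M; second substrate 0.60 equiv; free enzyme 0.078 mol%; added ligand 41 µM; run made earlier
- flask: starting material 0.10 M; second substrate 1.20 equiv; free enzyme 0.078 mol%; added ligand 41 µM

autumn run (percent of the starting material charged)

| time / min | target / % | starting material / % |
|---|---|---|
| 0.200 | 22.4 | 78.3 |
| 0.667 | 50.8 | 48.5 |
| 1.00 | 57.7 | 41.8 |
| 1.50 | 60.3 | 40.3 |
| 2.50 | 60.2 | 40.6 |
| 3.00 | 60.1 | 39.3 |

(each reading ± 0.5 percentage points)

1. apparent order in second substrate when 50% of the starting material are converted (percent change of the rate of making target for one percent more second substrate charged)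

- what was read earlier has a scatter of 0.5 percentage points, one standard deviation
- steps under discussion: starting material + free enzyme <-> first complex; first complex -> loaded enzyme + first product; second substrate + loaded enzyme <-> second complex; second complex -> free enzyme + target; free enzyme + added ligand <-> idle complex
- no earlier run changes the charge of second substrate; that part of a forecast is a guess

Take one percent more charge, with the same amount used up. At 50% conversion the flask has a leverage of 1.71, the second substrate charged over the second substrate left. What is left in the flask then grows by more than one percent. So the full wait gives an order of 1.71 and no wait gives zero. I take the real order as leverage times waiting share, the part of a turn spent waiting for second substrate.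

The autumn run gives the wait. Its target readings level off near 60.3%. I treat the gap to that plateau as shrinking pseudo-first-order, and the readings give a lifetime of 0.257 min. So I put the wait, per whole charge of starting material, at that lifetime over the second substrate left, counted in equivalents. In the autumn opening this is 0.527 min of the 0.893 min needed per whole charge. I scale the remainder with one over the starting material left. At 50% in the flask, the wait is 0.367 min against 0.650 min. The share is 0.361 and my order is 0.618.

The forecast, a little lower, says 0.58, within 0.38 to 0.85: “so the order with respect to the charge is about 0.58”.

The flask gives 0.35, lower than my figure.

    starting material + free enzyme ⇌ first complex (K = 3.90 M⁻¹, k = 1200 M⁻¹ s⁻¹)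
    first complex → loaded enzyme + first product (k = 530 s⁻¹)
    second substrate + loaded enzyme ⇌ second complex (K = 42.0 M⁻¹, k = 1600 M⁻¹ s⁻¹)
    second complex → free enzyme + target (k = 410 s⁻¹)
    free enzyme + added ligand ⇌ idle complex, settled at all times (K = 31000 M⁻¹)

That order belongs to a rate of 0.0834 M min⁻¹ at 0.439 min. Divided by the leverage, it puts the waiting share at 0.205. Twice the charge raises what is left at that conversion by a factor of 2.71. If the wait shrinks by that factor and that share holds up to that conversion, the time to reach it changes by a factor of 0.871. The run with twice the second substrate gives a factor of 0.881 on that time.

The runs were generated by integration with made-up constants; scatter was added.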